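**Retrosynthetic overview**
1. Target 21 ⇐ acid hydrolysis of the two aryl MOM ethers and fluoride cleavage of the 7‑O‑TIPS ether of the protected (3S)‑3‑hydroxyisoflavanone 19.
2. Ring C of 19 ⇐ one‑flask alkylative–acylative (4+2) annulation: C2–C3 by alkylation of the lithium enolate of dioxolanone 10 with the aryl chloromethyl ether 14, then C4–C4a by bromine–lithium exchange and attack of C4a on the acylal carbonyl, with loss of pivalaldehyde.
3. Enabling feature: C3 carries OH and aryl next to the C4 carbonyl, so ring C hides an aryl‑glycolic (α‑hydroxy) acid that can be tied up with pivalaldehyde as a chiral 1,3‑dioxolan‑4‑one (nucleophilic at C3, electrophilic at C4); O1–C2H2 is a formaldehyde‑level carbon on the phenol oxygen of ring A, and C4a is ortho to O1.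
4. 10 ⇐ (R)‑aryl‑glycolic acid 8 ⇐ asymmetric transfer hydrogenation of glyoxylate 6 ⇐ ortho‑lithiation/oxalylation, bromination and Stille prenylation of bis‑MOM 3‑methoxycatechol; 14 ⇐ 4‑bromoresorcinol.
5. Ring order: rings A and B are bought as arenes; the temporary dioxolanone ring is closed in step 7 and opened again in step 11, where ring C, the only ring made, is formed.

Key step: step 11

Remark (stereochemistry): C3 of the target is (S) (CIP order OH > C4 > C2 > aryl). Because CH2OAr outranks the aryl group, this centre derives from the (R)‑aryl‑glycolic acid when the new carbon takes the place of the α‑hydrogen.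

**Ring B fragment**

Step 1
Reactants: 1 3‑methoxybenzene‑1,2‑diol (3‑methoxycatechol)
Product: 2 1‑methoxy‑2,3‑bis(methoxymethoxy)benzene
Conditions: MOMCl, i‑Pr2NEt, CH2Cl2, 0 °C → rt
Reagents that add atoms: chloromethyl methyl ether, COCCl
Why: Williamson‑type O‑alkylation of both phenols gives MOM acetals that should survive base, organometallics and Pd and that serve as ortho‑directing groups in step 2.

Step 2
Reactants: 2 1‑methoxy‑2,3‑bis(methoxymethoxy)benzene
Product: 4 ethyl [4‑methoxy‑2,3‑bis(methoxymethoxy)phenyl](oxo)acetate, via aryllithium 3 (not isolated)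
Conditions: n‑BuLi, TMEDA, THF, 0 °C; then cannulated into diethyl oxalate (excess), THF, −78 °C; NH4Cl (aq)
Reagents that add atoms: diethyl oxalate, CCOC(=O)C(=O)OCC
Why: Directed ortho‑metalation should occur next to the OMOM group, a stronger director than OMe, and inverse addition to excess oxalate at −78 °C should stop the acylation at the α‑keto ester.

Step 3
Reactants: 4 ethyl [4‑methoxy‑2,3‑bis(methoxymethoxy)phenyl](oxo)acetate
Product: 5 ethyl [5‑bromo‑4‑methoxy‑2,3‑bis(methoxymethoxy)phenyl](oxo)acetate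
Conditions: NBS, MeCN, 0 °C → rt, dark
Reagents that add atoms: N‑bromosuccinimide, O=C1CCC(=O)N1Br
Why: Electrophilic aromatic bromination should go to C5, which is ortho to OMe, para to the 2‑OMOM group and meta to the deactivating keto ester, whereas C6 is ortho to the acyl group and para only to the twisted central oxygen.

Step 4
Reactants: 5 ethyl [5‑bromo‑4‑methoxy‑2,3‑bis(methoxymethoxy)phenyl](oxo)acetate
Product: 6 ethyl [4‑methoxy‑2,3‑bis(methoxymethoxy)‑5‑(3‑methylbut‑2‑en‑1‑yl)phenyl](oxo)acetate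
Conditions: tributyl(3‑methylbut‑2‑en‑1‑yl)stannane, Pd(PPh3)4 (cat.), DMF, 90 °C
Reagents that add atoms: tributyl(3‑methylbut‑2‑en‑1‑yl)stannane, CCCC[Sn](CCCC)(CCCC)CC=C(C)C
Why: Stille coupling of the aryl bromide should transfer the prenyl group through its unsubstituted α‑carbon under neutral conditions that keto ester and acetals tolerate.

Step 5
Reactants: 6 ethyl [4‑methoxy‑2,3‑bis(methoxymethoxy)‑5‑(3‑methylbut‑2‑en‑1‑yl)phenyl](oxo)acetate
Product: 7 ethyl (2R)‑hydroxy[4‑methoxy‑2,3‑bis(methoxymethoxy)‑5‑(3‑methylbut‑2‑en‑1‑yl)phenyl]acetate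
Conditions: RuCl(p‑cymene)[(S,S)‑TsDPEN] (cat.), HCO2H–Et3N (5:2), DMF, 25 °C
Reagents that add atoms: none
Why: Noyori–Ikariya asymmetric transfer hydrogenation of the aryl α‑keto ester should set the (R)‑carbinol centre by catalyst control (outer‑sphere hydride/proton transfer to the Si face, expected for the (S,S) catalyst by the aryl CH/π model, the enantiomeric catalyst being used should the sense prove opposite), and the isolated trisubstituted alkene is inert to this catalyst.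

Step 6
Reactants: 7 ethyl (2R)‑hydroxy[4‑methoxy‑2,3‑bis(methoxymethoxy)‑5‑(3‑methylbut‑2‑en‑1‑yl)phenyl]acetate
Product: 8 (2R)‑hydroxy[4‑methoxy‑2,3‑bis(methoxymethoxy)‑5‑(3‑methylbut‑2‑en‑1‑yl)phenyl]acetic acid
Conditions: LiOH·H2O, THF–H2O, 0 °C; then cold dilute HCl to pH 3
Reagents that add atoms: lithium hydroxide, [Li+].[OH-]
Why: Ester saponification at 0 °C should give the acid without racemisation of the α‑hydroxy centre, and the MOM acetals are stable to base and to a brief cold acidification.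

Step 7
Reactants: 8 (2R)‑hydroxy[4‑methoxy‑2,3‑bis(methoxymethoxy)‑5‑(3‑methylbut‑2‑en‑1‑yl)phenyl]acetic acid
Product: 10 (2R,5R)‑2‑tert‑butyl‑5‑[4‑methoxy‑2,3‑bis(methoxymethoxy)‑5‑(3‑methylbut‑2‑en‑1‑yl)phenyl]‑1,3‑dioxolan‑4‑one (cis), via bis‑TMS derivative 9 (not isolated)
Conditions: TMSCl, Et3N, CH2Cl2, 0 °C → rt; then t‑BuCHO, TMSOTf (cat.), CH2Cl2, −78 °C; pyridine quench
Reagents that add atoms: pivalaldehyde, CC(C)(C)C=O
Why: Silyl‑modified acetalisation (TMSOTf‑catalysed condensation of the bis‑silylated hydroxy acid with the aldehyde) under kinetic control at −78 °C should give the cis‑2,5‑disubstituted dioxolanone, so the acetal centre (2R) is set by the existing C5 centre, while the catalytic low‑temperature conditions should spare the aryl MOM ethers; crystallisation should remove any trans isomer and raise the enantiomeric purity.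

**Ring A fragment**

Step 8
Reactants: 11 4‑bromobenzene‑1,3‑diol (4‑bromoresorcinol)
Product: 12 2‑bromo‑5‑[(triisopropylsilyl)oxy]phenol
Conditions: TIPSCl (1 equiv), imidazole, DMF, −20 → 0 °C
Reagents that add atoms: chlorotriisopropylsilane, CC(C)[Si](Cl)(C(C)C)C(C)C
Why: Silyl ether formation with the bulky chlorosilane should take place at the hydroxyl remote from bromine, because the ortho‑bromo hydroxyl is hindered and weakly hydrogen‑bonded.

Step 9
Reactants: 12 2‑bromo‑5‑[(triisopropylsilyl)oxy]phenol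
Product: 13 {4‑bromo‑3‑[(methylsulfanyl)methoxy]phenoxy}triisopropylsilane
Conditions: NaH, DMF, 0 °C; ClCH2SMe, NaI (cat.), 0 °C → rt
Reagents that add atoms: chloromethyl methyl sulfide, CSCCl
Why: Williamson etherification of the sodium phenoxide with the Finkelstein‑activated α‑chloro sulfide should give the O,S‑acetal, the meta TIPS ether being too hindered to migrate.

Step 10
Reactants: 13 {4‑bromo‑3‑[(methylsulfanyl)methoxy]phenoxy}triisopropylsilane
Product: 14 [4‑bromo‑3‑(chloromethoxy)phenoxy]triisopropylsilane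
Conditions: SO2Cl2, CH2Cl2, −78 → 0 °C; volatiles removed in vacuo, used at once
Reagents that add atoms: sulfuryl chloride, O=S(=O)(Cl)Cl
Why: Chlorinolysis of the O,S‑acetal (S‑chlorination, then loss of methanesulfenyl chloride from the chlorosulfonium ion) should give the α‑chloro ether, the sulfide reacting far faster than the brominated ring at low temperature.

**Annulation and end game**

Step 11
Reactants: 10 (2R,5R)‑2‑tert‑butyl‑5‑[4‑methoxy‑2,3‑bis(methoxymethoxy)‑5‑(3‑methylbut‑2‑en‑1‑yl)phenyl]‑1,3‑dioxolan‑4‑one; 14 [4‑bromo‑3‑(chloromethoxy)phenoxy]triisopropylsilane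
Product: 19 (3S)‑3‑hydroxy‑3‑[4‑methoxy‑2,3‑bis(methoxymethoxy)‑5‑(3‑methylbut‑2‑en‑1‑yl)phenyl]‑7‑[(triisopropylsilyl)oxy]‑2,3‑dihydro‑4H‑chromen‑4‑one, via lithium enolate 15 (not isolated), via alkylated dioxolanone 16 (not isolated), via aryllithium 17 (not isolated), via lithium hemiketal 18 (not isolated)
Conditions: LiHMDS (1.05 equiv), THF, −78 °C; 14 (1.0 equiv), −78 °C; then t‑BuLi (3.1 equiv), −100 → −78 °C; AcOH, −78 °C → rt
Reagents that add atoms: none
Why: LiHMDS converts 10 into the planar lithium enolate 15, whose C3 carbon is alkylated by the α‑chloro ether 14 (forming C2–C3), and bromine–lithium exchange with t‑BuLi then turns the C–Br carbon into the aryllithium 17, which adds to the acylal carbonyl (forming C4–C4a) to give the lithium hemiketal 18 that collapses on protonation to the C4 ketone, the free C3 hydroxyl and pivalaldehyde. The closest known reaction types are the alkylation of 2‑tert‑butyl‑1,3‑dioxolan‑4‑one enolates (self‑regeneration of stereocentres) and the Parham cyclisation of an aryllithium onto a carboxylic acid derivative, run here in one flask as a formal (4+2) annulation. Ring C is closed by 6‑exo‑trig attack of the aryl carbanion on the C4 carbonyl. The new stereocentre C3 is controlled by the tert‑butyl group on the acetal carbon, which blocks one face of enolate 15 so that the CH2 electrophile enters trans to it and takes the place of the former hydrogen [(2R,5R) → (2R,5S) → (3S)]; after this it is quaternary and cannot epimerise. The step needs C‑ over O‑alkylation (lithium enolate in THF without dipolar cosolvent, SN2‑biased electrophile with an electron‑poor aryloxy group), exchange faster than carbonyl addition (t‑BuLi at −100 °C, carbonyl next to a quaternary carbon, one equivalent only re‑lithiating the liberated HMDS) and no second addition (the ketone is set free from 18 only on quenching), while the site of ring closure is fixed by the bromine para to the silyloxy group.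

Step 12
Reactants: 19 (3S)‑3‑hydroxy‑3‑[4‑methoxy‑2,3‑bis(methoxymethoxy)‑5‑(3‑methylbut‑2‑en‑1‑yl)phenyl]‑7‑[(triisopropylsilyl)oxy]‑2,3‑dihydro‑4H‑chromen‑4‑one
Product: 20 (3S)‑3,7‑dihydroxy‑3‑[4‑methoxy‑2,3‑bis(methoxymethoxy)‑5‑(3‑methylbut‑2‑en‑1‑yl)phenyl]‑2,3‑dihydro‑4H‑chromen‑4‑one
Conditions: TBAF, AcOH, THF, 0 °C
Reagents that add atoms: none
Why: Fluoride‑mediated desilylation (driven by the Si–F bond) should free the 7‑hydroxyl, the acetic acid buffer keeping the α‑ketol away from basic conditions.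

Step 13
Reactants: 20 (3S)‑3,7‑dihydroxy‑3‑[4‑methoxy‑2,3‑bis(methoxymethoxy)‑5‑(3‑methylbut‑2‑en‑1‑yl)phenyl]‑2,3‑dihydro‑4H‑chromen‑4‑one
Product: 21 (3S)‑3‑[2,3‑dihydroxy‑4‑methoxy‑5‑(3‑methylbut‑2‑en‑1‑yl)phenyl]‑3,7‑dihydroxy‑2,3‑dihydro‑4H‑chromen‑4‑one (target)
Conditions: 3 M aq. HCl, THF, 40 °C
Reagents that add atoms: none
Why: Acid‑catalysed acetal hydrolysis should remove both aryl MOM ethers; the aqueous, alcohol‑free medium lets any hemiketal between the 2'‑hydroxyl and C4 revert to the ketone, the prenyl group has no free ortho hydroxyl to cyclise onto, and ionisation at C3 is disfavoured by the adjacent carbonyl, so the stereocentre should be retained.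

**Compound list**
1 | 3‑methoxybenzene‑1,2‑diol | COc1cccc(O)c1O | starting material
2 | 1‑methoxy‑2,3‑bis(methoxymethoxy)benzene | COCOc1cccc(OC)c1OCOC | intermediate
3 | [4‑methoxy‑2,3‑bis(methoxymethoxy)phenyl]lithium (formed in the flask) | [Li]c1ccc(OC)c(OCOC)c1OCOC | intermediate
4 | ethyl [4‑methoxy‑2,3‑bis(methoxymethoxy)phenyl](oxo)acetate | CCOC(=O)C(=O)c1ccc(OC)c(OCOC)c1OCOC | intermediate
5 | ethyl [5‑bromo‑4‑methoxy‑2,3‑bis(methoxymethoxy)phenyl](oxo)acetate | CCOC(=O)C(=O)c1cc(Br)c(OC)c(OCOC)c1OCOC | intermediate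
6 | ethyl [4‑methoxy‑2,3‑bis(methoxymethoxy)‑5‑(3‑methylbut‑2‑en‑1‑yl)phenyl](oxo)acetate | CCOC(=O)C(=O)c1cc(CC=C(C)C)c(OC)c(OCOC)c1OCOC | intermediate
7 | ethyl (2R)‑hydroxy[4‑methoxy‑2,3‑bis(methoxymethoxy)‑5‑(3‑methylbut‑2‑en‑1‑yl)phenyl]acetate | CCOC(=O)[C@H](O)c1cc(CC=C(C)C)c(OC)c(OCOC)c1OCOC | intermediate
8 | (2R)‑hydroxy[4‑methoxy‑2,3‑bis(methoxymethoxy)‑5‑(3‑methylbut‑2‑en‑1‑yl)phenyl]acetic acid | OC(=O)[C@H](O)c1cc(CC=C(C)C)c(OC)c(OCOC)c1OCOC | intermediate
9 | trimethylsilyl (2R)‑[4‑methoxy‑2,3‑bis(methoxymethoxy)‑5‑(3‑methylbut‑2‑en‑1‑yl)phenyl][(trimethylsilyl)oxy]acetate (formed in the flask) | C[Si](C)(C)OC(=O)[C@H](O[Si](C)(C)C)c1cc(CC=C(C)C)c(OC)c(OCOC)c1OCOC | intermediate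
10 | (2R,5R)‑2‑tert‑butyl‑5‑[4‑methoxy‑2,3‑bis(methoxymethoxy)‑5‑(3‑methylbut‑2‑en‑1‑yl)phenyl]‑1,3‑dioxolan‑4‑one (cis) | CC(C)(C)[C@H]1OC(=O)[C@@H](c2cc(CC=C(C)C)c(OC)c(OCOC)c2OCOC)O1 | intermediate
11 | 4‑bromobenzene‑1,3‑diol | Oc1ccc(Br)c(O)c1 | starting material
12 | 2‑bromo‑5‑[(triisopropylsilyl)oxy]phenol | CC(C)[Si](Oc1ccc(Br)c(O)c1)(C(C)C)C(C)C | intermediate
13 | {4‑bromo‑3‑[(methylsulfanyl)methoxy]phenoxy}triisopropylsilane | CSCOc1cc(O[Si](C(C)C)(C(C)C)C(C)C)ccc1Br | intermediate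
14 | [4‑bromo‑3‑(chloromethoxy)phenoxy]triisopropylsilane | ClCOc1cc(O[Si](C(C)C)(C(C)C)C(C)C)ccc1Br | intermediate
15 | lithium (2R)‑2‑tert‑butyl‑5‑[4‑methoxy‑2,3‑bis(methoxymethoxy)‑5‑(3‑methylbut‑2‑en‑1‑yl)phenyl]‑1,3‑dioxol‑4‑olate (formed in the flask) | CC(C)(C)[C@H]1OC(O[Li])=C(c2cc(CC=C(C)C)c(OC)c(OCOC)c2OCOC)O1 | intermediate
16 | (2R,5S)‑5‑({2‑bromo‑5‑[(triisopropylsilyl)oxy]phenoxy}methyl)‑2‑tert‑butyl‑5‑[4‑methoxy‑2,3‑bis(methoxymethoxy)‑5‑(3‑methylbut‑2‑en‑1‑yl)phenyl]‑1,3‑dioxolan‑4‑one (formed in the flask) | CC(C)(C)[C@H]1OC(=O)[C@@](COc2cc(O[Si](C(C)C)(C(C)C)C(C)C)ccc2Br)(c2cc(CC=C(C)C)c(OC)c(OCOC)c2OCOC)O1 | intermediate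
17 | aryllithium of 16, lithium in place of bromine (formed in the flask) | CC(C)(C)[C@H]1OC(=O)[C@@](COc2cc(O[Si](C(C)C)(C(C)C)C(C)C)ccc2[Li])(c2cc(CC=C(C)C)c(OC)c(OCOC)c2OCOC)O1 | intermediate
18 | lithium hemiketal alkoxide: 2‑tert‑butyl‑1,3‑dioxolane cis‑fused across C3–C4 of the chromane, O–Li on C4, with O–Li, ring‑B aryl and tert‑butyl on the same face (formed in the flask) | CC(C)(C)[C@H]1O[C@]2(O[Li])c3ccc(O[Si](C(C)C)(C(C)C)C(C)C)cc3OC[C@]2(c2cc(CC=C(C)C)c(OC)c(OCOC)c2OCOC)O1 | intermediate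
19 | (3S)‑3‑hydroxy‑3‑[4‑methoxy‑2,3‑bis(methoxymethoxy)‑5‑(3‑methylbut‑2‑en‑1‑yl)phenyl]‑7‑[(triisopropylsilyl)oxy]‑2,3‑dihydro‑4H‑chromen‑4‑one | COc1c(CC=C(C)C)cc([C@]2(O)COc3cc(O[Si](C(C)C)(C(C)C)C(C)C)ccc3C2=O)c(OCOC)c1OCOC | intermediate
20 | (3S)‑3,7‑dihydroxy‑3‑[4‑methoxy‑2,3‑bis(methoxymethoxy)‑5‑(3‑methylbut‑2‑en‑1‑yl)phenyl]‑2,3‑dihydro‑4H‑chromen‑4‑one | COc1c(CC=C(C)C)cc([C@]2(O)COc3cc(O)ccc3C2=O)c(OCOC)c1OCOC | intermediate
21 | (3S)‑3‑[2,3‑dihydroxy‑4‑methoxy‑5‑(3‑methylbut‑2‑en‑1‑yl)phenyl]‑3,7‑dihydroxy‑2,3‑dihydro‑4H‑chromen‑4‑one | COc1c(CC=C(C)C)cc([C@]2(O)COc3cc(O)ccc3C2=O)c(O)c1O | target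

**Step count:** 13 steps in total; the longest linear sequence is 10 steps (steps 1–7, 11, 12, 13); the ring A branch is 3 steps (8–10).

**Steps most likely to fail**

Step 11. The hard α‑chloro ether may alkylate the enolate on oxygen, and in the second stage tert‑butyllithium may add to the acylal carbonyl, or the hemiketal may collapse early so that the freed ketone is attacked again. The fallback separates the two bond formations and changes the acyl acceptor. It sets out from 10 and 14: the alkylation alone (LiHMDS, THF, −78 °C) is worked up and 16 is isolated. Aminolysis of its dioxolanone with N,O‑dimethylhydroxylamine hydrochloride and i‑PrMgCl (THF, −20 → 0 °C) releases pivalaldehyde and should give the Weinreb amide (2S)‑3‑{2‑bromo‑5‑[(triisopropylsilyl)oxy]phenoxy}‑2‑hydroxy‑N‑methoxy‑N‑methyl‑2‑[4‑methoxy‑2,3‑bis(methoxymethoxy)‑5‑(3‑methylbut‑2‑en‑1‑yl)phenyl]propanamide F1. After deprotonation of the hydroxyl with n‑BuLi, t‑BuLi at −100 °C effects the classical Parham cyclisation onto the Weinreb amide, whose chelated tetrahedral adduct cannot react twice, and work‑up returns to the route at 19.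

Step 13. The finished skeleton may not survive acid: the liberated 2'‑hydroxyl can add to the C4 carbonyl, the prenyl double bond can be hydrated or hydrochlorinated, and released formaldehyde can recombine with the electron‑rich rings. The fallback moves the removal of the acetals to a stage where neither ketone nor tertiary carbinol exists and ends with fluoride alone. It sets out from 10:
- ZnBr2 and n‑PrSH (CH2Cl2, 0 °C) cleave both MOM ethers to (2R,5R)‑2‑tert‑butyl‑5‑[2,3‑dihydroxy‑4‑methoxy‑5‑(3‑methylbut‑2‑en‑1‑yl)phenyl]‑1,3‑dioxolan‑4‑one F2.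
- TBSOTf and 2,6‑lutidine give (2R,5R)‑5‑[2,3‑bis(tert‑butyldimethylsilyloxy)‑4‑methoxy‑5‑(3‑methylbut‑2‑en‑1‑yl)phenyl]‑2‑tert‑butyl‑1,3‑dioxolan‑4‑one F3.
- The one‑flask annulation of step 11 with 14 then runs through the lithium enolate of the bis‑TBS dioxolanone F4, the (2R,5S)‑alkylated bis‑TBS dioxolanone F5, its aryllithium F6 and the cis‑fused lithium hemiketal F7 to (3S)‑3‑[2,3‑bis(tert‑butyldimethylsilyloxy)‑4‑methoxy‑5‑(3‑methylbut‑2‑en‑1‑yl)phenyl]‑3‑hydroxy‑7‑[(triisopropylsilyl)oxy]‑2,3‑dihydro‑4H‑chromen‑4‑one F8.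
- TBAF buffered with AcOH removes all three silyl groups in one operation, and the route is rejoined at 21.

Step 4. The prenyl group may be transferred through its γ‑carbon (reverse‑prenyl isomer), or oxidative addition at the hindered, electron‑rich bromide may be slow enough for protodestannylation to compete. The fallback builds the prenyl group in two stages without regiochemical ambiguity. It sets out from 5: Stille coupling with allyltributylstannane (Pd(PPh3)4, DMF, 90 °C) should give ethyl [5‑allyl‑4‑methoxy‑2,3‑bis(methoxymethoxy)phenyl](oxo)acetate F9. Olefin cross‑metathesis with 2‑methyl‑2‑butene (Grubbs second‑generation catalyst, 40 °C) then converts the allyl into the prenyl group and comes back to the route at 6.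

**Further compounds**
F1 | step 11 | (2S)‑3‑{2‑bromo‑5‑[(triisopropylsilyl)oxy]phenoxy}‑2‑hydroxy‑N‑methoxy‑N‑methyl‑2‑[4‑methoxy‑2,3‑bis(methoxymethoxy)‑5‑(3‑methylbut‑2‑en‑1‑yl)phenyl]propanamide | CON(C)C(=O)[C@@](O)(COc1cc(O[Si](C(C)C)(C(C)C)C(C)C)ccc1Br)c1cc(CC=C(C)C)c(OC)c(OCOC)c1OCOC
F2 | step 13 | (2R,5R)‑2‑tert‑butyl‑5‑[2,3‑dihydroxy‑4‑methoxy‑5‑(3‑methylbut‑2‑en‑1‑yl)phenyl]‑1,3‑dioxolan‑4‑one | CC(C)(C)[C@H]1OC(=O)[C@@H](c2cc(CC=C(C)C)c(OC)c(O)c2O)O1
F3 | step 13 | (2R,5R)‑5‑[2,3‑bis(tert‑butyldimethylsilyloxy)‑4‑methoxy‑5‑(3‑methylbut‑2‑en‑1‑yl)phenyl]‑2‑tert‑butyl‑1,3‑dioxolan‑4‑one | CC(C)(C)[C@H]1OC(=O)[C@@H](c2cc(CC=C(C)C)c(OC)c(O[Si](C)(C)C(C)(C)C)c2O[Si](C)(C)C(C)(C)C)O1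
F4 | step 13 | lithium enolate of the bis‑TBS dioxolanone | CC(C)(C)[C@H]1OC(O[Li])=C(c2cc(CC=C(C)C)c(OC)c(O[Si](C)(C)C(C)(C)C)c2O[Si](C)(C)C(C)(C)C)O1
F5 | step 13 | (2R,5S)‑alkylated bis‑TBS dioxolanone | CC(C)(C)[C@H]1OC(=O)[C@@](COc2cc(O[Si](C(C)C)(C(C)C)C(C)C)ccc2Br)(c2cc(CC=C(C)C)c(OC)c(O[Si](C)(C)C(C)(C)C)c2O[Si](C)(C)C(C)(C)C)O1
F6 | step 13 | aryllithium of the alkylated bis‑TBS dioxolanone | CC(C)(C)[C@H]1OC(=O)[C@@](COc2cc(O[Si](C(C)C)(C(C)C)C(C)C)ccc2[Li])(c2cc(CC=C(C)C)c(OC)c(O[Si](C)(C)C(C)(C)C)c2O[Si](C)(C)C(C)(C)C)O1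
F7 | step 13 | cis‑fused lithium hemiketal of the bis‑TBS series | CC(C)(C)[C@H]1O[C@]2(O[Li])c3ccc(O[Si](C(C)C)(C(C)C)C(C)C)cc3OC[C@]2(c2cc(CC=C(C)C)c(OC)c(O[Si](C)(C)C(C)(C)C)c2O[Si](C)(C)C(C)(C)C)O1
F8 | step 13 | (3S)‑3‑[2,3‑bis(tert‑butyldimethylsilyloxy)‑4‑methoxy‑5‑(3‑methylbut‑2‑en‑1‑yl)phenyl]‑3‑hydroxy‑7‑[(triisopropylsilyl)oxy]‑2,3‑dihydro‑4H‑chromen‑4‑one | COc1c(CC=C(C)C)cc([C@]2(O)COc3cc(O[Si](C(C)C)(C(C)C)C(C)C)ccc3C2=O)c(O[Si](C)(C)C(C)(C)C)c1O[Si](C)(C)C(C)(C)C
F9 | step 4 | ethyl [5‑allyl‑4‑methoxy‑2,3‑bis(methoxymethoxy)phenyl](oxo)acetate | CCOC(=O)C(=O)c1cc(CC=C)c(OC)c(OCOC)c1OCOC
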